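The new flasks take the same amounts, 20 mM of substrate and 12.0 mM of second nucleophile, and differ in when those amounts enter.

| setting | Thursday's | Sunday's | Monday's | Tuesday's | midnight | winter | autumn | dusk |
|---|---|---|---|---|---|---|---|---|
| substrate | 20 mM | 10 mM | 15 mM | 20 mM | 20 mM | 20 mM | 20 mM (fed, over 8.0 min) | 20 mM |
| second nucleophile | 12 mM | 12 mM | 12 mM | 18 mM | 12.0 mM (fed, over 2.0 min) | 12.0 mM (fed, over 8.0 min) | 12.0 mM | 12.0 mM |
| solid first nucleophile | 12 mM | 12 mM | 12 mM | 12 mM | 12.0 mM | 12.0 mM | 12.0 mM | 12.0 mM |
| remark | run made earlier | run made earlier | run made earlier | run made earlier | all else is in the flask from the start; the feed brings no volume worth counting | all else is in the flask from the start; the feed brings no volume worth counting | all else is in the flask from the start; the feed brings no volume worth counting | everything together at the start |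
| time |  |  |  |  | 10 min | 10 min | 10 min | 10 min |

| run | time / min | solvolysis product / % | target / % | substrate / % |
|---|---|---|---|---|
| Thursday's | 0.667 | 10.2 | 0.5 | 69.4 |
| Thursday's | 2.00 | 29.5 | 0.7 | 33.4 |
| Thursday's | 4.00 | 43.3 | 0 | 11.7 |
| Thursday's | 5.00 | 46.6 | 0 | 6.4 |
| Thursday's | 8.00 | 49.9 | 0 | 1.2 |
| Thursday's | 10.0 | 50.0 | 0.9 | 0.7 |
| Sunday's | 0.833 | 11.9 | 0 | 64.0 |
| Sunday's | 1.33 | 17.6 | 0.5 | 48.6 |
| Sunday's | 2.00 | 23.7 | 0.8 | 33.3 |
| Sunday's | 4.00 | 34.2 | 1.0 | 11.8 |
| Sunday's | 6.00 | 38.9 | 0.8 | 2.7 |
| Sunday's | 10.0 | 40.1 | 0 | 0.9 |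
| Monday's | 0.833 | 13.1 | 1.0 | 64.0 |
| Monday's | 1.33 | 19.2 | 0.4 | 48.3 |
| Monday's | 2.00 | 26.3 | 0.4 | 34.1 |
| Monday's | 4.00 | 38.6 | 1.0 | 10.6 |
| Monday's | 6.00 | 42.9 | 0.2 | 3.8 |
| Monday's | 10.0 | 45.0 | 1.2 | 0 |
| Tuesday's | 0.833 | 10.2 | 0.3 | 62.6 |
| Tuesday's | 2.50 | 24.9 | 0.1 | 25.0 |
| Tuesday's | 5.00 | 33.8 | 0.8 | 6.9 |
| Tuesday's | 8.00 | 35.9 | 0 | 2.1 |
| Tuesday's | 10.0 | 36.4 | 0 | 0 |

(each reading ± 0.5 percentage points)

- solid first nucleophile is a solid; its amount is given per volume of the solution
- candidate steps: substrate -> intermediate; first nucleophile + intermediate -> target; second nucleophile + intermediate -> other capture product; intermediate -> solvolysis product; second nucleophile <-> dormant form; target <-> isomer of the product; solid first nucleophile <-> first nucleophile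
- at the start none of the solid first nucleophile is in solution

1. the flask with the highest amount of solvolysis product, in percent of the substrate charged ("all alike" if they lie within 1.5 percentage points) (midnight / winter / autumn / dusk / all alike)
2. final solvolysis product, as a percentage of the substrate charged, in midnight
3. final solvolysis product, as a percentage of the substrate charged, in winter
4. final solvolysis product, as a percentage of the substrate charged, in autumn
5. final solvolysis product, as a percentage of the substrate charged, in dusk

Where does the intermediate go? In Thursday's run target stands at 0.9% at 10.0 min, so the contest is between solvolysis and capture, and the ratio of solvolysis to capture at any moment goes as a constant over c(second nucleophile). Summing this ratio as c falls gives: solvolysis product = constant × ln(c at start / c at end). Thursday's run ends at 50.0%, so counting the rest as capture, c falls to 2.00 mM. That gives c(even) = 5.58 mM, an apparent value: the c(second nucleophile) at which solvolysis and capture would run at equal rates if capture were the one thing lowering c, a selectivity factor in concentration units. Tuesday's run reads 5.94 mM.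

How much second nucleophile stands while the substrate goes? Thursday's readings give 0.548 min⁻¹, a half-life of 1.26 min. By then winter has received 1.90 mM, below c(even), and midnight 7.58 mM, above it, while dusk began with 12.0 mM. This reckoning therefore puts winter highest, then midnight, then dusk.

What of autumn? The sum follows the fall of c, not the timing of the substrate, so autumn heads for Thursday's end but still holds 1.50 mM of substrate at 10 min. That remainder would have split at c near 2.00 mM, so this reckoning gives autumn 44.5%, below dusk.

The forecast names winter, with midnight 61%, winter 81%, autumn 45.3% and dusk 50%, “with the nucleophile consumed stoichiometrically and no dormant-form effect needed”. Its autumn figure lies a little above the one reckoned here.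

Winter gives 79.3%, the highest, against midnight 59.7%, dusk 50.1% and autumn 44.7%.

    substrate → intermediate (k = 0.00910 s⁻¹)
    first nucleophile + intermediate → target (k = 87.0 L mol⁻¹ s⁻¹)
    second nucleophile + intermediate → other capture product (k = 210 L mol⁻¹ s⁻¹)
    intermediate → solvolysis product (k = 0.870 s⁻¹)
    second nucleophile ⇌ dormant form (K = 0.570, k = 0.0120 s⁻¹)
    target ⇌ isomer of the product (K = 3.30, k = 0.00950 s⁻¹)
    solid first nucleophile ⇌ first nucleophile, rate k7*(cs7 - [first nucleophile]) while solid is left; crystals form when [first nucleophile] > cs7 (solubility = 1.50 mM, k = 0.00380 s⁻¹)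

At 10.0 min winter holds 44.6% of its second nucleophile free, beside 3.05 mM of dormant form. Winter's figure moves by 5 points at a charge of 7.95 mM or 16.7 mM. Carried to autumn read at 40 min, with substrate at 0%, the apparent c(even) and the reckoned fall of c to 2.00 mM give 50.0%, and that flask stands at 49.6%.

The readings come from a simulation for an exercise, and the scatter is random.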